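## The problem

The target **28** is a 3β-acetoxy-9α-hydroxy labdane. It is a trans-fused decalin (ring A = C1–C5 plus C10, ring B = C5–C10) whose C9 carries a two-carbon arm (C11–C12) ending in an α-substituted butenolide (C13=C14, lactone carbonyl C16, OCH2 = C15). Five stereocentres (C3, C5, C8, C9, C10) lie on the bicycle; C4, C10 and C9 are fully substituted and C10 and C9 are adjacent, so a quaternary carbon must be made next to a tertiary carbinol. Only C3, a secondary carbinol, is cheaply set by reagent control, and it can then steer ring formation through its equatorial preference on ring A. The axial C10 methyl (C20) shields the β face of C9, so the C9 oxygen has to arrive on the α face of a carbon that already bears C11; the equatorial C17 methyl on C8 is the thermodynamic epimer, because the axial one would be syn-diaxial to C20. The tertiary C9 carbinol (dehydration, retro-aldol or acyloin shift when a carbonyl flanks it), the butenolide (base, hydride, hydrogenation) and the acetate (hydride, organometallics) are fragile, so the last two must come late. The enabling feature is that C5–C10 and C8–C9 lie 1,4 across ring B while C1–C4 bridge C10 and C5 with four carbons. With C9=C10 as an alkene and C5=C6–C7=C8 as a diene, one [4+2] closes both rings and creates quaternary C10; a donor oxygen on C8 next to an ester on C9 is then a masked β-keto ester, from which the C9 hydroxyl and the C8 methyl follow.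

## Retrosynthesis

**28 ⇒ 27 ⇒ 26, then C12–C13.** The acetate is put on last (27 → 28) and the C3 oxygen travels as a TBS ether (26). The side chain is cut at C12–C13, between an sp3 carbon and the lactone α-carbon, giving vinyl carbinol **23** and 3-bromofuran-2(5H)-one **24**. Cutting C9–C11 instead would need a carbon nucleophile to attack a C9 ketone from the shielded β face; cutting C11–C12 would leave C11 at the carbonyl level. This cut brings the butenolide in intact and leaves all five stereocentres in 23. The forward reaction must hydroborate a hindered vinyl group and couple the borane under base mild enough for a butenolide.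

**23 ⇒ 22 ⇒ 21 ⇒ 20 (C11=C12).** The vinyl group is traced to aldehyde **22**, diol **21** and α-hydroxy ester **20**, so that C11 is the ester carbon of the cycloaddition and only C12 is added. The alternative of carrying an aldehyde through the earlier steps is rejected because the ester is needed for the C9 chemistry. The precursor loses one carbon and no stereocentre. The forward steps ask only for reduction, oxidation without glycol cleavage, and methylenation of an α-hydroxy aldehyde.

**20 ⇒ 19 (C8–H) and 19 ⇒ 18 (C8=C17).** The C17 methyl is traced to the exocyclic alkene **19** and this to ketone **18**. A hydrogen-atom-transfer hydrogenation is chosen over catalytic or hydroxyl-directed hydrogenation, because both of those would deliver hydrogen to the open α face and give the axial methyl. The forward steps need a non-basic methylenation of an α-ketol and a radical hydrogenation that ends at the equatorial methyl.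

**18 ⇒ 17 (C9–O).** The tertiary hydroxyl is removed to give β-keto ester **17**. This order, carbon first and oxygen second at C9, is dictated by the C20 methyl: any reagent meets C9 from the α face, which is where the oxygen must be. The precursor loses its most sensitive group. The forward reaction is an enolate hydroxylation.

**17 ⇒ 16 ⇒ 14.** Redox adjustment (ketone to alcohol, alkane to alkene, alcohol to TES ether) turns the β-keto ester into cycloadduct **14**, with C8–OTES, C9–CO2Me and a C6=C7 alkene. C8 and C9 of 14 are both erased on the way to 17, so only the ring fusion of 14 matters.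

**14 ⇒ 13 (C5–C10 and C8–C9).** Both ring B bonds are cut in a retro-[4+2], opening ring A as well, to acyclic triene **13** with a single stereocentre (C3). Against single-bond cuts of ring B (aldol, Michael, cation–olefin) this removes two rings, two bonds and four stereocentres at once and is polarity-matched (donor at C8, acceptor at C9). The forward reaction needs ester-endo approach and control of the diene face by C3.

**13 ⇒ 12 ⇒ 10 + 11.** The silyl dienol ether is the γ-enolisation product of enal **12**, so no diene has to be built by olefination. Enal 12 is cut at C6=C7 by cross-metathesis into terminal alkene **10** and crotonaldehyde **11**. The forward steps need chemoselective metathesis (the trisubstituted enoate must stay out) and E-selective soft enolisation.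

**10 ⇒ 8 (C9–C11 and C10–C20).** The (E)-β-methyl enoate is cut into a terminal alkyne, a methyl group and a methoxycarbonyl group. Carboalumination fixes the alkene geometry by syn addition, which a phosphonate olefination of a methyl ketone would not.

**8 ⇒ 7 ⇒ 6 ⇒ 5 ⇒ 1 + 2 (C2–C3).** Silyl ether **8** comes from (S)-alcohol **7**, set by catalytic reduction of ketone **6**, whose two flanks (tertiary alkyl against primary alkyl) differ strongly. The ketone is reached from racemic alcohol **5**, made from 2,2-dimethylpent-4-enal **1** and the Grignard reagent of bromide **2**. The alkyne is carried as its C-silyl derivative, since an alkylmagnesium halide cannot coexist with a terminal alkyne C–H.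

## Roads not taken

**Alternative 1:** Ring B is cut at C6–C7 and C8–C9, leaving a finished ring A. In the forward step Et3B/O2 turns the primary iodide **A1** into a C6 radical, which adds to acrolein **A2**; the resulting boron enolate closes onto the C9 ketone to give **A3**, with the tertiary carbinol and a formyl group on C8.
- Merits: the C9 carbinol is made in the ring-closing step without enolate oxidation, and the C8 substituent is epimerisable, so the equatorial configuration is under thermodynamic control. On these two points this road is better than the chosen plan, which relies on the facial course of a radical hydrogenation.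
- Weak points: A1 already holds three stereocentres (C3, C5, C10) with C5 wedged between two quaternary carbons, so making it is a problem of the same size as the decalin itself. The C9 configuration depends on the face of an acyclic ketone. A3 is a β-hydroxy aldehyde open to retro-aldol and dehydration. The formyl group must still be deoxygenated to methyl, and the benzyloxybutyl arm rebuilt into the butenolide.
- Comparison: the chosen plan sets against it the formation of both rings and the ring-fusion pair in one step from a chain with one stereocentre, and a two-step completion of the side chain.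

**Alternative 2:** The cut is C4–C5 and C9–C10. MeAlCl2 opens the (S)-epoxide of **A4** at C4, the E-alkene attacks through C5 and the β-keto ester enol closes on C10 through C9, giving hydroxy keto ester **A5**.
- Merits: A4 needs only a few steps from cheap acyclic building blocks, and A5 is the O-desilyl form of **17**, so this road reaches the common β-keto ester in roughly half the steps. In step count up to 17 it is clearly the better route, and the chair–chair folding gives the trans fusion and 3β-hydroxyl reliably.
- Weak points: a cationic bicyclisation partitions between C- and O-termination by the enol, monocyclic products and elimination. Enantiopurity rests on site- and face-selective epoxidation of one alkene in a polyene.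
- Comparison: the chosen plan sets against it a pericyclic closure whose outcome is fixed by alkene geometry and not by cation partitioning, and an adduct that arrives with C3 protected and the C8 oxygen differentiated.

**Alternative 3:** Only C5–C10 is cut. Anodic oxidation of the enol ether of **A6** gives a radical cation that the allylsilane attacks at C10 through C5; loss of silicon and solvent capture at C9 give ring A acetal **A7**, with quaternary C10 and a C5 vinyl group.
- Merits: an umpolung that forms the hindered C5–C10 bond under mild, reagent-free conditions and leaves two handles (C9 aldehyde, C6=C7).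
- Weak points: only ring A and one skeletal bond are made. The C5/C10 relation must be controlled across a forming ring with no second anchor. C9 arrives at the aldehyde level and must become a tertiary carbinol bearing C11, and the whole of ring B (C7–C8, C8–C9) and C17 are still to come.
- Comparison: the chosen plan forms the same C5–C10 bond together with C8–C9 and ring B in the same operation; the electrochemical route is in no respect shorter for this target.

Key step: step 8

Conventions and assumptions:
- Bicyclic compounds are named on the labdane skeleton (C1–C10 decalin, C11 on C9, C17 on C8, C18/C19 on C4, C20 on C10). β is the face of C20; all bicycles are trans-fused (5α-H, 10β-CH3); "8βH" means that the C17 methyl is α (equatorial).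
- Compounds 1, 2, 11 and 24 are taken as purchasable.

## Route

Step 1
Reactants: 1 2,2-dimethylpent-4-enal; 2 (4-bromobut-1-yn-1-yl)trimethylsilane
Product: 5 rac-4,4-dimethylnon-1-en-8-yn-5-ol, via Grignard reagent 3 (not isolated), via C-silylated alkynol 4 (not isolated)
Conditions: 2, Mg, THF, rt→40 °C; then 1, 0 °C; NH4Cl (aq); crude in MeOH, K2CO3, rt
Reagents that add atoms: none
Why: Grignard addition to a non-enolisable α-quaternary aldehyde forms C2–C3; the alkyne is carried as its C-SiMe3 derivative because an alkylmagnesium halide would deprotonate a terminal alkyne, and K2CO3/MeOH then cleaves the C(sp)–Si bond. The racemic carbinol is corrected in steps 2 and 3.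

Step 2
Reactants: 5 rac-4,4-dimethylnon-1-en-8-yn-5-ol
Product: 6 4,4-dimethylnon-1-en-8-yn-5-one
Conditions: Dess–Martin periodinane, NaHCO3, CH2Cl2, 0 °C→rt
Reagents that add atoms: none
Why: Dess–Martin oxidation of a hindered secondary alcohol; alkene and terminal alkyne are inert.

Step 3
Reactants: 6 4,4-dimethylnon-1-en-8-yn-5-one
Product: 7 (5S)-4,4-dimethylnon-1-en-8-yn-5-ol
Conditions: (R)-2-methyl-CBS-oxazaborolidine (20 mol %), catecholborane, toluene, −78→−40 °C; MeOH, then NaOH (aq) wash
Reagents that add atoms: none
Why: Corey–Bakshi–Shibata reduction; the tertiary alkyl flank acts as the large group and the primary chain as the small one, so the (R)-catalyst should deliver hydride to the face that gives the (S)-carbinol (C3 of the target). Catecholborane does not hydroborate the alkene or alkyne at this temperature.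

Step 4
Reactants: 7 (5S)-4,4-dimethylnon-1-en-8-yn-5-ol
Product: 8 tert-butyl{[(5S)-4,4-dimethylnon-1-en-8-yn-5-yl]oxy}dimethylsilane
Conditions: TBSOTf, 2,6-lutidine, CH2Cl2, 0 °C
Reagents that add atoms: tert-butyldimethylsilyl triflate, CC(C)(C)[Si](C)(C)OS(=O)(=O)C(F)(F)F
Why: Silylation of a neopentyl-type secondary alcohol needs the triflate; the TBS ether is chosen to outlast the later TES ether and all organometallic steps.

Step 5
Reactants: 8 tert-butyl{[(5S)-4,4-dimethylnon-1-en-8-yn-5-yl]oxy}dimethylsilane
Product: 10 methyl (2E,6S)-6-[(tert-butyldimethylsilyl)oxy]-3,7,7-trimethyldeca-2,9-dienoate, via alkenylalane 9 (not isolated)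
Conditions: AlMe3, Cp2ZrCl2 (0.3 equiv), CH2Cl2, 0 °C→rt; then ClCO2Me, 0 °C→rt
Reagents that add atoms: trimethylaluminium, C[Al](C)C; methyl chloroformate, COC(=O)Cl
Why: Negishi carboalumination adds CH3 and Al syn across the terminal alkyne (CH3 to the internal carbon), and acylation of the alkenylalane with the chloroformate proceeds with retention, so the ester ends cis to the methyl (E). The monosubstituted alkene is far slower than the alkyne under these conditions.

Step 6
Reactants: 10 methyl (2E,6S)-6-[(tert-butyldimethylsilyl)oxy]-3,7,7-trimethyldeca-2,9-dienoate; 11 crotonaldehyde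
Product: 12 methyl (2E,6S,9E)-6-[(tert-butyldimethylsilyl)oxy]-3,7,7-trimethyl-11-oxoundeca-2,9-dienoate
Conditions: 11 (5 equiv), RuCl2(H2IMes)(=CH-C6H4-2-O-i-Pr) (second-generation Hoveyda–Grubbs catalyst, 5 mol %), CH2Cl2, 40 °C
Reagents that add atoms: none
Why: Olefin cross-metathesis of an unhindered terminal alkene with an excess of an enal gives the (E)-enal with loss of propene; the trisubstituted, electron-poor enoate does not enter the catalytic cycle.

Step 7
Reactants: 12 methyl (2E,6S,9E)-6-[(tert-butyldimethylsilyl)oxy]-3,7,7-trimethyl-11-oxoundeca-2,9-dienoate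
Product: 13 methyl (2E,6S,8E,10E)-6-[(tert-butyldimethylsilyl)oxy]-3,7,7-trimethyl-11-[(triethylsilyl)oxy]undeca-2,8,10-trienoate
Conditions: TESOTf (1.2 equiv), Et3N, Et2O, −78→0 °C; pentane extraction, filtration through Et3N-deactivated silica
Reagents that add atoms: triethylsilyl triflate, CC[Si](CC)(CC)OS(=O)(=O)C(F)(F)F
Why: Soft enolisation: O-silylation of the aldehyde and γ-deprotonation at C5 give the 1-silyloxy diene; the new C5=C6 bond should be E because the quaternary C4 cannot sit cis to C7, and the enol ether forms E from the s-trans enal. The ester is much less basic and is not enolised by one equivalent of triflate at low temperature.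

Step 8
Reactants: 13 methyl (2E,6S,8E,10E)-6-[(tert-butyldimethylsilyl)oxy]-3,7,7-trimethyl-11-[(triethylsilyl)oxy]undeca-2,8,10-trienoate
Product: 14 methyl 3β-[(tert-butyldimethylsilyl)oxy]-8β-[(triethylsilyl)oxy]-12,13,14,15,16,17-hexanorlabd-6-en-11-oate
Conditions: Me2AlCl (1.2 equiv), CH2Cl2 (0.01 M), −78→−20 °C; Et3N, then NaHCO3/Rochelle salt (aq)
Reagents that add atoms: none
Why: The Me2AlCl-bound (E)-enoate (C9=C10) and the (E,E)-1-silyloxy diene (C5=C6–C7=C8) combine in a normal-demand, suprafacial [4+2] that is concerted but asynchronous, C5–C10 bonding running ahead because the largest diene HOMO coefficient (C5, remote from oxygen) meets the largest enoate LUMO coefficient (C10). The closest known reaction type is the Lewis-acid-promoted intramolecular Diels–Alder reaction of terminally activated 1,7,9-decatrienoates, here with a 1-silyloxy diene. Ring B closes by the cycloaddition itself (C5–C10 and C8–C9, six-membered), and ring A is the six-membered ring traced by the four-carbon tether C1–C4 in a chair-like fold. C9 and C10 keep the cis relation of ester and methyl of the (E)-alkene, C8 follows from the (E)-enol ether in the endo mode (OTES cis to the ester), and the trans C5/C10 fusion follows from ester-endo, tether-exo approach. The absolute sense of all four centres comes from C3, whose OTBS group sits equatorial on the chair tether and so selects one diene face. The step needs endo and π-facial selectivity: the first is secured by the Lewis-acid-bound ester lying under C6–C7 at low temperature, the second by the equatorial preference of the C3 substituent beside the C4 gem-dimethyl group, which also favours the folded conformer. Regiochemistry is fixed by the tether and reinforced by the donor on C8 facing the acceptor on C9. Only the C5/C10 relation must be right for the route, since C8 and C9 are re-set later, and Me2AlCl also scavenges protic acid, which protects the dienol silyl ether.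

Step 9
Reactants: 14 methyl 3β-[(tert-butyldimethylsilyl)oxy]-8β-[(triethylsilyl)oxy]-12,13,14,15,16,17-hexanorlabd-6-en-11-oate
Product: 16 methyl 3β-[(tert-butyldimethylsilyl)oxy]-8β-hydroxy-12,13,14,15,16,17-hexanorlabdan-11-oate, via saturated bis-silyl ether 15 (not isolated)
Conditions: H2 (1 atm), 10% Pd/C, EtOAc, rt; filter; PPTS (0.2 equiv), MeOH, rt
Reagents that add atoms: none
Why: Heterogeneous hydrogenation of the cis-disubstituted C6=C7 alkene in a neutral solvent, followed by acid-catalysed methanolysis, which removes the TES ether while the hindered secondary TBS ether at C3 stays.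

Step 10
Reactants: 16 methyl 3β-[(tert-butyldimethylsilyl)oxy]-8β-hydroxy-12,13,14,15,16,17-hexanorlabdan-11-oate
Product: 17 methyl 3β-[(tert-butyldimethylsilyl)oxy]-8-oxo-12,13,14,15,16,17-hexanorlabdan-11-oate
Conditions: Dess–Martin periodinane, NaHCO3, CH2Cl2, rt
Reagents that add atoms: none
Why: Dess–Martin oxidation of a β-hydroxy ester to the β-keto ester; C9 becomes epimerisable and is expected to rest with the ester equatorial (β).

Step 11
Reactants: 17 methyl 3β-[(tert-butyldimethylsilyl)oxy]-8-oxo-12,13,14,15,16,17-hexanorlabdan-11-oate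
Product: 18 methyl 3β-[(tert-butyldimethylsilyl)oxy]-9α-hydroxy-8-oxo-12,13,14,15,16,17-hexanorlabdan-11-oate
Conditions: KN(SiMe3)2, THF, −78 °C; 2-(phenylsulfonyl)-3-phenyloxaziridine, −78 °C; NH4Cl (aq) at −78 °C
Reagents that add atoms: 2-(phenylsulfonyl)-3-phenyloxaziridine (Davis oxaziridine), O=S(=O)(c1ccccc1)N1OC1c1ccccc1
Why: Enolate hydroxylation of a β-keto ester with an N-sulfonyl oxaziridine; the planar C9 enolate carbon is attacked axially from the α face, anti to the axial C20 methyl on the neighbouring carbon, which puts OH α and leaves the ester β. Cold quench avoids acyloin shift of the product alkoxide.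

Step 12
Reactants: 18 methyl 3β-[(tert-butyldimethylsilyl)oxy]-9α-hydroxy-8-oxo-12,13,14,15,16,17-hexanorlabdan-11-oate
Product: 19 methyl 3β-[(tert-butyldimethylsilyl)oxy]-9α-hydroxy-12,13,14,15,16-pentanorlabd-8(17)-en-11-oate
Conditions: Zn, CH2Br2, TiCl4, THF (reagent pre-formed at 0 °C); then 18 in CH2Cl2, 0 °C→rt
Reagents that add atoms: dibromomethane, BrCBr
Why: Lombardo (Takai-type) methylenation with the zinc/titanium gem-dimetal reagent, which is non-basic, selective for ketones over esters, tolerant of free hydroxyl groups and effective on hindered ketones; a phosphorus ylide would risk retro-Claisen or acyloin chemistry of the α-ketol.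

Step 13
Reactants: 19 methyl 3β-[(tert-butyldimethylsilyl)oxy]-9α-hydroxy-12,13,14,15,16-pentanorlabd-8(17)-en-11-oate
Product: 20 methyl 3β-[(tert-butyldimethylsilyl)oxy]-9α-hydroxy-8βH-12,13,14,15,16-pentanorlabdan-11-oate
Conditions: Mn(dpm)3 (10 mol %), PhSiH3, t-BuOOH, i-PrOH, rt
Reagents that add atoms: none
Why: Metal-hydride hydrogen-atom-transfer (Mukaiyama-type) hydrogenation of a 1,1-disubstituted alkene: H• adds to C17 and the tertiary C8 radical should take its second hydrogen axially (β), giving the thermodynamically preferred equatorial 8α-methyl and avoiding the syn-diaxial C17/C20 arrangement. Ester, free hydroxyl and silyl ether are inert to these conditions.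

Step 14
Reactants: 20 methyl 3β-[(tert-butyldimethylsilyl)oxy]-9α-hydroxy-8βH-12,13,14,15,16-pentanorlabdan-11-oate
Product: 21 3β-[(tert-butyldimethylsilyl)oxy]-8βH-12,13,14,15,16-pentanorlabdane-9α,11-diol
Conditions: LiAlH4, THF, 0 °C→rt; Fieser work-up
Reagents that add atoms: none
Why: Hydride reduction of a hindered α-hydroxy ester to the 1,2-diol; the TBS ether is stable.

Step 15
Reactants: 21 3β-[(tert-butyldimethylsilyl)oxy]-8βH-12,13,14,15,16-pentanorlabdane-9α,11-diol
Product: 22 3β-[(tert-butyldimethylsilyl)oxy]-9α-hydroxy-8βH-12,13,14,15,16-pentanorlabdan-11-al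
Conditions: (COCl)2, DMSO, CH2Cl2, −78 °C; Et3N, −78→0 °C
Reagents that add atoms: none
Why: Swern oxidation takes the primary alcohol to the aldehyde without glycol cleavage; the tertiary hydroxyl cannot be oxidised and the α-carbon is quaternary, so no epimerisation is possible.

Step 16
Reactants: 22 3β-[(tert-butyldimethylsilyl)oxy]-9α-hydroxy-8βH-12,13,14,15,16-pentanorlabdan-11-al
Product: 23 3β-[(tert-butyldimethylsilyl)oxy]-8βH-13,14,15,16-tetranorlabd-11-en-9α-ol
Conditions: Ph3PCH3Br (3 equiv), KOt-Bu, THF, 0 °C→rt
Reagents that add atoms: methyltriphenylphosphonium bromide, C[P+](c1ccccc1)(c1ccccc1)c1ccccc1.[Br-]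
Why: Wittig methylenation with excess ylide (one equivalent is taken by the hydroxyl) adds C12; the reaction is fast at 0 °C, which limits base-induced acyloin rearrangement of the α-hydroxy aldehyde.

Step 17
Reactants: 23 3β-[(tert-butyldimethylsilyl)oxy]-8βH-13,14,15,16-tetranorlabd-11-en-9α-ol; 24 3-bromofuran-2(5H)-one
Product: 26 3β-[(tert-butyldimethylsilyl)oxy]-9α-hydroxy-8βH-labd-13-en-16,15-olide, via B-alkyl-9-BBN 25 (not isolated)
Conditions: 9-BBN (2.5 equiv), THF, rt→50 °C; then 24, PdCl2(dppf) (10 mol %), AsPh3, Cs2CO3, DMF/THF/H2O, rt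
Reagents that add atoms: none
Why: Anti-Markovnikov hydroboration puts boron on C12, and B-alkyl Suzuki–Miyaura coupling with the α-bromo enoate-type bromide forms C12–C13 with the butenolide intact; AsPh3 speeds transmetalation so that the coupling runs at room temperature, where carbonate base should spare the lactone.

Step 18
Reactants: 26 3β-[(tert-butyldimethylsilyl)oxy]-9α-hydroxy-8βH-labd-13-en-16,15-olide
Product: 27 3β,9α-dihydroxy-8βH-labd-13-en-16,15-olide
Conditions: HF·pyridine, THF/pyridine, 0 °C→rt
Reagents that add atoms: none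
Why: Buffered fluoride cleavage of the secondary TBS ether under non-basic conditions, which the butenolide and the tertiary carbinol tolerate.

Step 19
Reactants: 27 3β,9α-dihydroxy-8βH-labd-13-en-16,15-olide
Product: 28 (2S,4aS,5R,6R,8aS)-5-hydroxy-1,1,4a,6-tetramethyl-5-[2-(2-oxo-2,5-dihydrofuran-3-yl)ethyl]decahydronaphthalen-2-yl acetate
Conditions: Ac2O, pyridine, DMAP (cat.), CH2Cl2, rt
Reagents that add atoms: acetic anhydride, CC(=O)OC(C)=O
Why: Acylation of the equatorial secondary 3β-hydroxyl; the tertiary 9α-hydroxyl, flanked by quaternary C10, does not react under these conditions.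

## Compound list

1 | 2,2-dimethylpent-4-enal | C=CCC(C)(C)C=O | starting material
2 | (4-bromobut-1-yn-1-yl)trimethylsilane | C[Si](C)(C)C#CCCBr | starting material
3 | [4-(trimethylsilyl)but-3-yn-1-yl]magnesium bromide (formed in situ) | C[Si](C)(C)C#CCC[Mg]Br | intermediate
4 | rac-4,4-dimethyl-9-(trimethylsilyl)non-1-en-8-yn-5-ol (formed in situ) | C=CCC(C)(C)C(O)CCC#C[Si](C)(C)C | intermediate
5 | rac-4,4-dimethylnon-1-en-8-yn-5-ol | C=CCC(C)(C)C(O)CCC#C | intermediate
6 | 4,4-dimethylnon-1-en-8-yn-5-one | C=CCC(C)(C)C(=O)CCC#C | intermediate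
7 | (5S)-4,4-dimethylnon-1-en-8-yn-5-ol | C=CCC(C)(C)[C@@H](O)CCC#C | intermediate
8 | tert-butyl{[(5S)-4,4-dimethylnon-1-en-8-yn-5-yl]oxy}dimethylsilane | C=CCC(C)(C)[C@@H](O[Si](C)(C)C(C)(C)C)CCC#C | intermediate
9 | {(1E,5S)-5-[(tert-butyldimethylsilyl)oxy]-2,6,6-trimethylnona-1,8-dien-1-yl}dimethylalumane (formed in situ) | C[Al](C)/C=C(\C)CC[C@H](O[Si](C)(C)C(C)(C)C)C(C)(C)CC=C | intermediate
10 | methyl (2E,6S)-6-[(tert-butyldimethylsilyl)oxy]-3,7,7-trimethyldeca-2,9-dienoate | COC(=O)/C=C(\C)CC[C@H](O[Si](C)(C)C(C)(C)C)C(C)(C)CC=C | intermediate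
11 | crotonaldehyde, (2E)-but-2-enal | C/C=C/C=O | starting material
12 | methyl (2E,6S,9E)-6-[(tert-butyldimethylsilyl)oxy]-3,7,7-trimethyl-11-oxoundeca-2,9-dienoate | COC(=O)/C=C(\C)CC[C@H](O[Si](C)(C)C(C)(C)C)C(C)(C)C/C=C/C=O | intermediate
13 | methyl (2E,6S,8E,10E)-6-[(tert-butyldimethylsilyl)oxy]-3,7,7-trimethyl-11-[(triethylsilyl)oxy]undeca-2,8,10-trienoate | COC(=O)/C=C(\C)CC[C@H](O[Si](C)(C)C(C)(C)C)C(C)(C)/C=C/C=C/O[Si](CC)(CC)CC | intermediate
14 | methyl 3β-[(tert-butyldimethylsilyl)oxy]-8β-[(triethylsilyl)oxy]-12,13,14,15,16,17-hexanorlabd-6-en-11-oate (trans-fused octalin; 9β-CO2Me, 9α-H) | CC(C)(C)[Si](C)(C)O[C@H]1CC[C@@]2(C)[C@@H](C=C[C@H](O[Si](CC)(CC)CC)[C@@H]2C(=O)OC)C1(C)C | intermediate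
15 | methyl 3β-[(tert-butyldimethylsilyl)oxy]-8β-[(triethylsilyl)oxy]-12,13,14,15,16,17-hexanorlabdan-11-oate (formed in situ) | CC(C)(C)[Si](C)(C)O[C@H]1CC[C@@]2(C)[C@@H](CC[C@H](O[Si](CC)(CC)CC)[C@@H]2C(=O)OC)C1(C)C | intermediate
16 | methyl 3β-[(tert-butyldimethylsilyl)oxy]-8β-hydroxy-12,13,14,15,16,17-hexanorlabdan-11-oate | CC(C)(C)[Si](C)(C)O[C@H]1CC[C@@]2(C)[C@@H](CC[C@H](O)[C@@H]2C(=O)OC)C1(C)C | intermediate
17 | methyl 3β-[(tert-butyldimethylsilyl)oxy]-8-oxo-12,13,14,15,16,17-hexanorlabdan-11-oate | CC(C)(C)[Si](C)(C)O[C@H]1CC[C@@]2(C)[C@@H](CCC(=O)[C@@H]2C(=O)OC)C1(C)C | intermediate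
18 | methyl 3β-[(tert-butyldimethylsilyl)oxy]-9α-hydroxy-8-oxo-12,13,14,15,16,17-hexanorlabdan-11-oate | CC(C)(C)[Si](C)(C)O[C@H]1CC[C@@]2(C)[C@@H](CCC(=O)[C@]2(O)C(=O)OC)C1(C)C | intermediate
19 | methyl 3β-[(tert-butyldimethylsilyl)oxy]-9α-hydroxy-12,13,14,15,16-pentanorlabd-8(17)-en-11-oate | CC(C)(C)[Si](C)(C)O[C@H]1CC[C@@]2(C)[C@@H](CCC(=C)[C@]2(O)C(=O)OC)C1(C)C | intermediate
20 | methyl 3β-[(tert-butyldimethylsilyl)oxy]-9α-hydroxy-8βH-12,13,14,15,16-pentanorlabdan-11-oate (8α-methyl) | CC(C)(C)[Si](C)(C)O[C@H]1CC[C@@]2(C)[C@@H](CC[C@@H](C)[C@]2(O)C(=O)OC)C1(C)C | intermediate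
21 | 3β-[(tert-butyldimethylsilyl)oxy]-8βH-12,13,14,15,16-pentanorlabdane-9α,11-diol | CC(C)(C)[Si](C)(C)O[C@H]1CC[C@@]2(C)[C@@H](CC[C@@H](C)[C@]2(O)CO)C1(C)C | intermediate
22 | 3β-[(tert-butyldimethylsilyl)oxy]-9α-hydroxy-8βH-12,13,14,15,16-pentanorlabdan-11-al | CC(C)(C)[Si](C)(C)O[C@H]1CC[C@@]2(C)[C@@H](CC[C@@H](C)[C@]2(O)C=O)C1(C)C | intermediate
23 | 3β-[(tert-butyldimethylsilyl)oxy]-8βH-13,14,15,16-tetranorlabd-11-en-9α-ol | CC(C)(C)[Si](C)(C)O[C@H]1CC[C@@]2(C)[C@@H](CC[C@@H](C)[C@]2(O)C=C)C1(C)C | intermediate
24 | 3-bromofuran-2(5H)-one | O=C1OCC=C1Br | starting material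
25 | 12-(9-borabicyclo[3.3.1]nonan-9-yl)-3β-[(tert-butyldimethylsilyl)oxy]-8βH-13,14,15,16-tetranorlabdan-9α-ol (formed in situ) | CC(C)(C)[Si](C)(C)O[C@H]1CC[C@@]2(C)[C@@H](CC[C@@H](C)[C@]2(O)CCB2C3CCCC2CCC3)C1(C)C | intermediate
26 | 3β-[(tert-butyldimethylsilyl)oxy]-9α-hydroxy-8βH-labd-13-en-16,15-olide | CC(C)(C)[Si](C)(C)O[C@H]1CC[C@@]2(C)[C@@H](CC[C@@H](C)[C@]2(O)CCC2=CCOC2=O)C1(C)C | intermediate
27 | 3β,9α-dihydroxy-8βH-labd-13-en-16,15-olide | O[C@H]1CC[C@@]2(C)[C@@H](CC[C@@H](C)[C@]2(O)CCC2=CCOC2=O)C1(C)C | intermediate
28 | (2S,4aS,5R,6R,8aS)-5-hydroxy-1,1,4a,6-tetramethyl-5-[2-(2-oxo-2,5-dihydrofuran-3-yl)ethyl]decahydronaphthalen-2-yl acetate (3β-acetoxy-9α-hydroxy-8βH-labd-13-en-16,15-olide) | CC(=O)O[C@H]1CC[C@@]2(C)[C@@H](CC[C@@H](C)[C@]2(O)CCC2=CCOC2=O)C1(C)C | target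

## Step count and least certain steps

Total step count: 19. Longest linear sequence: 19 steps (1 → 28); compounds 2, 11 and 24 enter directly as coupling partners.

**Step 8 (key step).** The most likely failure is protodesilylation or ionisation of the dienol silyl ether by the aluminium Lewis acid before the rings close, returning enal 12 or oligomers. The second is leakage through the ester-exo transition state to the cis-fused decalin, because an ester is a modest endo director and the β-methyl raises the barrier. The fallback changes the donor group and the mode of activation; it sets out from 12 and returns at 16.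
- Enal 12 is converted with Ac2O, Et3N and DMAP at 80 °C into the acid-stable, chromatographable dienyl acetate F1.
- F1 is cyclised without any Lewis acid in toluene at about 180 °C (sealed tube, radical inhibitor) to the 8β-acetoxy octalin F2.
- F2 is hydrogenated (H2, Pd/C, EtOAc) to the saturated acetate F3.
- Brief methanolysis of F3 (K2CO3, MeOH, 0 °C), under which acetate exchange should outrun β-elimination, gives 16.

**Step 13.** The risk is poor facial selectivity in the hydrogen-atom delivery to the C8 radical. The axial (β) trajectory that gives the equatorial methyl passes the axial C20 methyl, so delivery from the α face may compete and give the axial 8β-methyl epimer. The fallback sets C8 by stereoelectronically controlled protonation; it sets out from 17 and returns at 20.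
- β-Keto ester 17 is converted (NaH, PhNTf2, THF) into the enol triflate F4.
- F4 is methylated by iron-catalysed cross-coupling (Fe(acac)3, MeMgBr, THF/NMP, −30 °C) to the tetrasubstituted enoate F5.
- Dissolving-metal conjugate reduction of F5 (Li, NH3, t-BuOH, THF, −78 °C) should protonate C8 axially, giving the 8α-methyl ester F6.
- Deprotonation of F6 (LiN(i-Pr)2, THF) and α-face hydroxylation of the ester enolate with the oxaziridine of step 11 give 20.

**Step 17.** The risks are base-induced opening or double-bond migration of the butenolide and slow transmetalation of a hindered, alkoxide-bearing alkylborane, which would end in protodeboronation. The fallback builds the lactone by enolate alkylation; it sets out from 23 and returns at 26.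
- Hydroboration–oxidation of 23 (9-BBN; NaBO3) gives the primary alcohol F7.
- Appel iodination (I2, PPh3, imidazole) gives the iodide F8.
- Alkylation of the lithium enolate of 3-(phenylsulfanyl)oxolan-2-one (excess, THF/DMPU, −78→0 °C) with F8 gives the α-alkyl-α-phenylsulfanyl lactone F9.
- Oxidation (mCPBA, −78 °C) gives the sulfoxide F10, whose thermal syn-elimination in toluene at 110 °C forms the endocyclic butenolide 26.

**Step 12.** The risks are incomplete methylenation of a ketone flanked by a fully substituted carbinol carbon and an acyloin-type 1,2-shift of the ester under the Lewis-acidic titanium reagent. The fallback is a Peterson olefination; it sets out from 18 and returns at 19.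
- Addition of Me3SiCH2Li/CeCl3 (THF, −78 °C) to the ketone, which outpaces attack on the hindered ester, gives the β-hydroxysilane F11.
- Syn-elimination with KH in THF gives 19.

## Further compounds

F1 | step 8 | methyl (2E,6S,8E,10E)-11-acetoxy-6-[(tert-butyldimethylsilyl)oxy]-3,7,7-trimethylundeca-2,8,10-trienoate | COC(=O)/C=C(\C)CC[C@H](O[Si](C)(C)C(C)(C)C)C(C)(C)/C=C/C=C/OC(C)=O
F2 | step 8 | methyl 8β-acetoxy-3β-[(tert-butyldimethylsilyl)oxy]-12,13,14,15,16,17-hexanorlabd-6-en-11-oate | CC(C)(C)[Si](C)(C)O[C@H]1CC[C@@]2(C)[C@@H](C=C[C@H](OC(C)=O)[C@@H]2C(=O)OC)C1(C)C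
F3 | step 8 | methyl 8β-acetoxy-3β-[(tert-butyldimethylsilyl)oxy]-12,13,14,15,16,17-hexanorlabdan-11-oate | CC(C)(C)[Si](C)(C)O[C@H]1CC[C@@]2(C)[C@@H](CC[C@H](OC(C)=O)[C@@H]2C(=O)OC)C1(C)C
F4 | step 13 | methyl 3β-[(tert-butyldimethylsilyl)oxy]-8-[(trifluoromethanesulfonyl)oxy]-12,13,14,15,16,17-hexanorlabd-8-en-11-oate | CC(C)(C)[Si](C)(C)O[C@H]1CC[C@@]2(C)[C@@H](CCC(OS(=O)(=O)C(F)(F)F)=C2C(=O)OC)C1(C)C
F5 | step 13 | methyl 3β-[(tert-butyldimethylsilyl)oxy]-12,13,14,15,16-pentanorlabd-8-en-11-oate | CC(C)(C)[Si](C)(C)O[C@H]1CC[C@@]2(C)[C@@H](CCC(C)=C2C(=O)OC)C1(C)C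
F6 | step 13 | methyl 3β-[(tert-butyldimethylsilyl)oxy]-8βH-12,13,14,15,16-pentanorlabdan-11-oate (9α-H) | CC(C)(C)[Si](C)(C)O[C@H]1CC[C@@]2(C)[C@@H](CC[C@@H](C)[C@@H]2C(=O)OC)C1(C)C
F7 | step 17 | 3β-[(tert-butyldimethylsilyl)oxy]-8βH-13,14,15,16-tetranorlabdane-9α,12-diol | CC(C)(C)[Si](C)(C)O[C@H]1CC[C@@]2(C)[C@@H](CC[C@@H](C)[C@]2(O)CCO)C1(C)C
F8 | step 17 | 3β-[(tert-butyldimethylsilyl)oxy]-12-iodo-8βH-13,14,15,16-tetranorlabdan-9α-ol | CC(C)(C)[Si](C)(C)O[C@H]1CC[C@@]2(C)[C@@H](CC[C@@H](C)[C@]2(O)CCI)C1(C)C
F9 | step 17 | 3β-[(tert-butyldimethylsilyl)oxy]-9α-hydroxy-13-(phenylsulfanyl)-8βH-labdan-16,15-olide (C13 epimers) | CC(C)(C)[Si](C)(C)O[C@H]1CC[C@@]2(C)[C@@H](CC[C@@H](C)[C@]2(O)CCC2(Sc3ccccc3)CCOC2=O)C1(C)C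
F10 | step 17 | 3β-[(tert-butyldimethylsilyl)oxy]-9α-hydroxy-13-(phenylsulfinyl)-8βH-labdan-16,15-olide (mixture of isomers) | CC(C)(C)[Si](C)(C)O[C@H]1CC[C@@]2(C)[C@@H](CC[C@@H](C)[C@]2(O)CCC2(S(=O)c3ccccc3)CCOC2=O)C1(C)C
F11 | step 12 | methyl 3β-[(tert-butyldimethylsilyl)oxy]-8,9α-dihydroxy-17-(trimethylsilyl)-12,13,14,15,16-pentanorlabdan-11-oate (C8 epimers) | CC(C)(C)[Si](C)(C)O[C@H]1CC[C@@]2(C)[C@@H](CCC(O)(C[Si](C)(C)C)[C@]2(O)C(=O)OC)C1(C)C
A1 | alternative 1 | 5-(benzyloxy)-1-{4-[(tert-butyldimethylsilyl)oxy]-2-(iodomethyl)-1,3,3-trimethylcyclohexyl}pentan-1-one (ring A with labdane 3β-OTBS, 5α-H, 10β-CH3) | CC(C)(C)[Si](C)(C)O[C@H]1CC[C@@](C(=O)CCCCOCc2ccccc2)(C)[C@@H](CI)C1(C)C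
A2 | alternative 1 | acrolein (prop-2-enal) | C=CC=O
A3 | alternative 1 | 9β-[4-(benzyloxy)butyl]-3β-[(tert-butyldimethylsilyl)oxy]-9α-hydroxy-4,4,10β-trimethyl-trans-decalin-8α-carbaldehyde (labdane locants) | CC(C)(C)[Si](C)(C)O[C@H]1CC[C@@]2(C)[C@@H](CC[C@@H](C=O)[C@]2(O)CCCCOCc2ccccc2)C1(C)C
A4 | alternative 2 | methyl (6E,10S)-10,11-epoxy-7,11-dimethyl-3-oxododec-6-enoate | COC(=O)CC(=O)CC/C=C(\C)CC[C@@H]1OC1(C)C
A5 | alternative 2 | methyl 3β-hydroxy-8-oxo-12,13,14,15,16,17-hexanorlabdan-11-oate | O[C@H]1CC[C@@]2(C)[C@@H](CCC(=O)[C@@H]2C(=O)OC)C1(C)C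
A6 | alternative 3 | tert-butyl{[(5S,7E)-1-methoxy-2,6,6-trimethyl-9-(trimethylsilyl)nona-1,7-dien-5-yl]oxy}dimethylsilane (enol ether geometry not specified) | COC=C(C)CC[C@H](O[Si](C)(C)C(C)(C)C)C(C)(C)/C=C/C[Si](C)(C)C
A7 | alternative 3 | tert-butyl{[4-(dimethoxymethyl)-3-ethenyl-2,2,4-trimethylcyclohexyl]oxy}dimethylsilane (ring A with labdane 3β-OTBS, 5α-H, 10β-CH3) | CC(C)(C)[Si](C)(C)O[C@H]1CC[C@@](C(OC)OC)(C)[C@@H](C=C)C1(C)C
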